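The route rests on cutting the tetrasubstituted C7=C11 alkene of the butenolide (ring B: O1–C12–C11–C7–C8; germacrane numbering, ring A = C1–C10). Because C8 carries the lactone oxygen and C11 carries C12 and C13, this alkene is a C7 ketone condensed with a C12-ester-tethered phosphonate carbanion. An intramolecular Horner–Wadsworth–Emmons olefination of an acyclic 1,3-diacyloxy ketone therefore closes ring B with C13–O already in place. The butenolide then acts as C8 nucleophile (vinylogous aldol to C9), ring A is closed at C2–C3 by Nozaki–Hiyama–Kishi coupling, and E1cB loss of the C9 acetate creates the C8=C9 alkene.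

Key step: step 9

Remark: RAMP, (R)-2-methylglycidol and (triisopropylsiloxy)methyl chloride are taken as purchasable; 11–13 are used as epimer mixtures at the phosphonate carbon and 21–25 as C8/C9 diastereomer mixtures, all of these centres being erased later.

Step 1
Reactants: 1 propargyl alcohol
Product: 2 (Z)-3-iodo-2-methylprop-2-en-1-ol
Conditions: MeMgBr (2.5 equiv), CuI (10 mol%), Et2O, −10 °C to rt; then I2, −78 to 0 °C
Reagents that add atoms: methylmagnesium bromide C[Mg]Br; iodine II
Why: Copper-catalysed anti-carbomagnesiation of the propargylic alkoxide (Duboudin–Normant reaction) puts methyl on the internal carbon and magnesium on the terminal carbon within a five-membered chelate, so iodinolysis should give the (Z)-vinyl iodide with iodine cis to CH2OH, the relationship that becomes C2 cis to C5 across C3=C4.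

Step 2
Reactants: 2 (Z)-3-iodo-2-methylprop-2-en-1-ol
Product: 3 (Z)-3-bromo-1-iodo-2-methylprop-1-ene
Conditions: CBr4, PPh3, CH2Cl2, 0 °C
Reagents that add atoms: carbon tetrabromide BrC(Br)(Br)Br
Why: Appel bromination converts the primary allylic alcohol into the bromide under neutral conditions without touching the vinyl iodide or its geometry.

Step 3
Reactants: 4 2,2-dimethyl-1,3-dioxan-5-one; 5 RAMP, (R)-1-amino-2-(methoxymethyl)pyrrolidine
Product: 6 RAMP hydrazone of 2,2-dimethyl-1,3-dioxan-5-one
Conditions: benzene, reflux, Dean–Stark trap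
Reagents that add atoms: none
Why: Condensation of the ketone with the hydrazine NH2 group gives the Enders hydrazone, a chiral and non-self-condensing enolate equivalent of the dihydroxyacetone unit C6–C7–C8.

Step 4
Reactants: 6 RAMP hydrazone of 2,2-dimethyl-1,3-dioxan-5-one; 3 (Z)-3-bromo-1-iodo-2-methylprop-1-ene
Product: 7 RAMP hydrazone of (4R)-4-[(2Z)-3-iodo-2-methylprop-2-en-1-yl]-2,2-dimethyl-1,3-dioxan-5-one
Conditions: t-BuLi (1.05 equiv), THF, −78 °C; then 3, −100 °C to rt
Reagents that add atoms: none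
Why: Enders hydrazone alkylation: the lithium azaenolate, rigidified by chelation of lithium to the methoxymethyl arm, is alkylated by the allylic bromide (SN2) from the unshielded face, RAMP leading to the (R) configuration at C6 (the mirror of the (S) outcome known for SAMP).

Step 5
Reactants: 7 RAMP hydrazone of (4R)-4-[(2Z)-3-iodo-2-methylprop-2-en-1-yl]-2,2-dimethyl-1,3-dioxan-5-one
Product: 9 (3R,5Z)-1,3-dihydroxy-6-iodo-5-methylhex-5-en-2-one, via dioxanone ketone 8 (not isolated)
Conditions: sat. aq. oxalic acid, Et2O, rt; then 2 N HCl, THF, rt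
Reagents that add atoms: water O
Why: Biphasic oxalic acid hydrolyses the hydrazone without epimerization (the auxiliary stays in the aqueous phase) and dilute HCl then cleaves the acetonide, exposing the C7 ketone flanked by the C6 and C8 hydroxyls.

Step 6
Reactants: 10 diethylphosphonoacetic acid
Product: 11 2-(diethoxyphosphoryl)-3-[(triisopropylsilyl)oxy]propanoic acid (racemic)
Conditions: LDA (2.1 equiv), THF, −78 °C; then (i-Pr)3SiOCH2Cl, −78 to −20 °C; cold 1 N HCl work-up
Reagents that add atoms: (triisopropylsiloxy)methyl chloride ClCO[Si](C(C)C)(C(C)C)C(C)C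
Why: The carboxylate–phosphonate dianion reacts at its far more nucleophilic carbon with the α-chloro ether (enolate alkylation), which installs C13 already carrying its oxygen as a robust, poorly nucleofugal silyl ether.

Step 7
Reactants: 9 (3R,5Z)-1,3-dihydroxy-6-iodo-5-methylhex-5-en-2-one; 11 2-(diethoxyphosphoryl)-3-[(triisopropylsilyl)oxy]propanoic acid
Product: 12 (3R,5Z)-3-hydroxy-6-iodo-5-methyl-2-oxohex-5-en-1-yl 2-(diethoxyphosphoryl)-3-[(triisopropylsilyl)oxy]propanoate
Conditions: EDC·HCl, DMAP (5 mol%), CH2Cl2, −20 °C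
Reagents that add atoms: none
Why: Carbodiimide (Steglich-type) esterification at low temperature should select the unhindered primary C8 hydroxyl over the secondary C6 hydroxyl, which is flanked by the ketone and the branched allyl chain.

Step 8
Reactants: 12 (3R,5Z)-3-hydroxy-6-iodo-5-methyl-2-oxohex-5-en-1-yl 2-(diethoxyphosphoryl)-3-[(triisopropylsilyl)oxy]propanoate
Product: 13 (3R,5Z)-6-iodo-3-(methacryloyloxy)-5-methyl-2-oxohex-5-en-1-yl 2-(diethoxyphosphoryl)-3-[(triisopropylsilyl)oxy]propanoate
Conditions: methacrylic anhydride, pyridine, DMAP (cat.), CH2Cl2, 0 °C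
Reagents that add atoms: methacrylic anhydride C=C(C)C(=O)OC(=O)C(C)=C
Why: DMAP-catalysed acylation installs the C6 methacrylate of the target at the outset, which removes the free α-ketol (no acyl migration or enediol isomerization in step 9) and leaves a non-enolizable ester.

Step 9
Reactants: 13 (3R,5Z)-6-iodo-3-(methacryloyloxy)-5-methyl-2-oxohex-5-en-1-yl 2-(diethoxyphosphoryl)-3-[(triisopropylsilyl)oxy]propanoate
Product: 14 (1R,3Z)-4-iodo-3-methyl-1-[5-oxo-4-{[(triisopropylsilyl)oxy]methyl}-2,5-dihydrofuran-3-yl]but-3-en-1-yl methacrylate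
Conditions: LiCl, i-Pr2NEt, MeCN, 0 °C to rt
Reagents that add atoms: none
Why: Lithium-assisted deprotonation of the phosphonate C11–H (the most acidic site) gives a chelated carbanion that adds to the C7 ketone and collapses through the oxaphosphetane with loss of diethyl phosphate, i.e. an intramolecular Horner–Wadsworth–Emmons olefination under Masamune–Roush conditions, the established way from α-(phosphonoacyloxy) ketones to butenolides. Ring B is closed in the 5-exo-trig mode (C11 attacks the C7 carbonyl carbon, the C=O bond lying outside the forming ring). No stereocenter is created; the geometry of the tetrasubstituted C7=C11 alkene is fixed by the ring, and the epimers of 13 at C11 converge. The step needs chemoselectivity for the ketone over the two esters and retention of the C6 configuration: the ketone is the only carbonyl within five-ring reach and is activated by two α-acyloxy groups, and the weak amine base with LiCl is chosen so that olefination outruns enolization toward C6. Reversible expulsion of triisopropylsilanolate from the β-silyloxy carbanion should be self-correcting, since re-addition to the resulting phosphonoacrylate regenerates the same carbanion.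

Step 10
Reactants: 15 (R)-2-methylglycidol; 16 1,3-dithiane
Product: 17 (2S)-3-(1,3-dithian-2-yl)-2-methylpropane-1,2-diol
Conditions: 16 (2.3 equiv), n-BuLi (2.2 equiv), THF, −30 °C; then 15, −30 to 0 °C
Reagents that add atoms: none
Why: Corey–Seebach epoxide opening: the lithiated dithiane attacks the unsubstituted epoxide carbon (SN2), so the C10 stereocenter of 15 is carried over unchanged and C2 enters as a masked aldehyde.

Step 11
Reactants: 17 (2S)-3-(1,3-dithian-2-yl)-2-methylpropane-1,2-diol
Product: 18 (2S)-3-(1,3-dithian-2-yl)-2-methyl-1,2-bis[(triethylsilyl)oxy]propane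
Conditions: TESOTf (2.4 equiv), 2,6-lutidine, CH2Cl2, −78 to 0 °C
Reagents that add atoms: triethylsilyl triflate CC[Si](CC)(CC)OS(=O)(=O)C(F)(F)F
Why: The silyl triflate with lutidine silylates both the primary and the hindered tertiary hydroxyl.

Step 12
Reactants: 18 (2S)-3-(1,3-dithian-2-yl)-2-methyl-1,2-bis[(triethylsilyl)oxy]propane
Product: 19 (2S)-3-(1,3-dithian-2-yl)-2-methyl-2-[(triethylsilyl)oxy]propanal
Conditions: (COCl)2, DMSO, CH2Cl2, −78 to −30 °C; then Et3N, −78 °C to rt
Reagents that add atoms: none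
Why: Under Swern conditions a primary triethylsilyl ether is cleaved and oxidized directly to the aldehyde while the tertiary one is inert, giving the non-enolizable C9 aldehyde with C10 unchanged.

Step 13
Reactants: 14 (1R,3Z)-4-iodo-3-methyl-1-[5-oxo-4-{[(triisopropylsilyl)oxy]methyl}-2,5-dihydrofuran-3-yl]but-3-en-1-yl methacrylate; 19 (2S)-3-(1,3-dithian-2-yl)-2-methyl-2-[(triethylsilyl)oxy]propanal
Product: 21 C8–C9 vinylogous aldol adduct (C9 alcohol; C8/C9 diastereomers; 6R,10S), via silyloxyfuran 20 (not isolated)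
Conditions: TBSOTf, Et3N, CH2Cl2, 0 °C; then 19, BF3·OEt2, −78 °C; aq. NaHCO3
Reagents that add atoms: tert-butyldimethylsilyl triflate CC(C)(C)[Si](C)(C)OS(=O)(=O)C(F)(F)F (silyl group present in 20 only, lost again before 21)
Why: Soft enolization at the γ-carbon C8 gives the aromatic 2-silyloxyfuran, whose vinylogous Mukaiyama aldol addition to the BF3-activated, non-enolizable aldehyde takes place at C8 (the α-carbon C11 is fully substituted) and forms the C8–C9 bond; the new C8 and C9 centres need no control because both become sp2 in step 17.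

Step 14
Reactants: 21 C8–C9 vinylogous aldol adduct
Product: 22 C9 acetate of 21
Conditions: Ac2O, pyridine, DMAP (cat.), CH2Cl2, 0 °C to rt
Reagents that add atoms: acetic anhydride CC(=O)OC(C)=O
Why: Acetylation caps the C9 hydroxyl (no lactol with the C2 aldehyde in step 16) and turns it into the leaving group for step 17.

Step 15
Reactants: 22 C9 acetate of 21
Product: 23 seco-aldehyde (C2 aldehyde; C3 vinyl iodide)
Conditions: MeI, CaCO3, MeCN/H2O (9:1), 40 °C
Reagents that add atoms: water O
Why: S-Methylation of the dithiane and hydrolysis under CaCO3 buffering liberate the C2 aldehyde under neutral conditions that spare the silyl ethers, the esters and the vinyl iodide.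

Step 16
Reactants: 23 seco-aldehyde
Product: 24 (2R,6R,10S)-macrocyclic allylic alcohol (ring A closed; C2–OH, C9–OAc, C10–OTES, C13–OTIPS, C6 methacrylate)
Conditions: CrCl2 (10 equiv), NiCl2 (1 mol%), DMSO/THF, rt, slow addition to 0.002 M
Reagents that add atoms: none
Why: Nozaki–Hiyama–Kishi coupling: zerovalent nickel formed in situ inserts into the vinyl carbon–iodine bond with retention of the (Z) geometry, transmetalation gives a vinyl derivative of trivalent chromium that adds only to the aldehyde, and high dilution favours closure of the ten-membered ring A at C2–C3; the C2 configuration is set under macrocyclic substrate control, the (2R) epimer shown being the one required and its preference remaining to be established.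

Step 17
Reactants: 24 (2R,6R,10S)-macrocyclic allylic alcohol
Product: 26 10-O-triethylsilyl 13-O-triisopropylsilyl ether of the target, via diacetate 25 (not isolated)
Conditions: Ac2O, Et3N, DMAP (cat.), CH2Cl2, 0 °C; then DBU, 0 °C
Reagents that add atoms: acetic anhydride CC(=O)OC(C)=O
Why: Acetylation of the allylic C2 hydroxyl gives the acetate of the target, and DBU then removes the acidic γ-proton at C8 so that the furanolate expels the C9 acetate (E1cB), the ring holding C10 on the C7 side and thereby giving the (E), ring-cis C8=C9 geometry from either C9 epimer.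

Step 18
Reactants: 26 10-O-triethylsilyl 13-O-triisopropylsilyl ether of the target
Product: 27 (2R,6R,10S,3Z,8E)-2-acetoxy-10,13-dihydroxy-6-(methacryloyloxy)germacra-3,7(11),8-trien-12,8-olide (CNP0122447.1)
Conditions: HF·pyridine, pyridine, THF, 0 °C to rt
Reagents that add atoms: none
Why: Buffered HF·pyridine cleaves the tertiary triethylsilyl and the primary triisopropylsilyl ether by Si–F bond formation without touching the acetate, the methacrylate or the acid-sensitive tertiary allylic alcohol.

Compound list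
1 | propargyl alcohol | C#CCO | starting material
2 | (Z)-3-iodo-2-methylprop-2-en-1-ol | OC/C(C)=C\I | intermediate
3 | (Z)-3-bromo-1-iodo-2-methylprop-1-ene | BrC/C(C)=C\I | intermediate
4 | 2,2-dimethyl-1,3-dioxan-5-one | CC1(C)OCC(=O)CO1 | starting material
5 | RAMP, (R)-1-amino-2-(methoxymethyl)pyrrolidine | COC[C@H]1CCCN1N | starting material
6 | RAMP hydrazone of 2,2-dimethyl-1,3-dioxan-5-one | CC1(C)OCC(=NN2CCC[C@@H]2COC)CO1 | intermediate
7 | RAMP hydrazone of (4R)-4-[(2Z)-3-iodo-2-methylprop-2-en-1-yl]-2,2-dimethyl-1,3-dioxan-5-one | CC1(C)OCC(=NN2CCC[C@@H]2COC)[C@@H](C/C(C)=C\I)O1 | intermediate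
8 | (4R)-4-[(2Z)-3-iodo-2-methylprop-2-en-1-yl]-2,2-dimethyl-1,3-dioxan-5-one | CC1(C)OCC(=O)[C@@H](C/C(C)=C\I)O1 | intermediate (not isolated)
9 | (3R,5Z)-1,3-dihydroxy-6-iodo-5-methylhex-5-en-2-one | OCC(=O)[C@H](O)C/C(C)=C\I | intermediate
10 | diethylphosphonoacetic acid | CCOP(=O)(OCC)CC(=O)O | starting material
11 | 2-(diethoxyphosphoryl)-3-[(triisopropylsilyl)oxy]propanoic acid (racemic) | CCOP(=O)(OCC)C(CO[Si](C(C)C)(C(C)C)C(C)C)C(=O)O | intermediate
12 | (3R,5Z)-3-hydroxy-6-iodo-5-methyl-2-oxohex-5-en-1-yl 2-(diethoxyphosphoryl)-3-[(triisopropylsilyl)oxy]propanoate (epimers at the phosphonate carbon) | CCOP(=O)(OCC)C(CO[Si](C(C)C)(C(C)C)C(C)C)C(=O)OCC(=O)[C@H](O)C/C(C)=C\I | intermediate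
13 | (3R,5Z)-6-iodo-3-(methacryloyloxy)-5-methyl-2-oxohex-5-en-1-yl 2-(diethoxyphosphoryl)-3-[(triisopropylsilyl)oxy]propanoate (epimers at the phosphonate carbon) | CCOP(=O)(OCC)C(CO[Si](C(C)C)(C(C)C)C(C)C)C(=O)OCC(=O)[C@H](OC(=O)C(C)=C)C/C(C)=C\I | intermediate
14 | (1R,3Z)-4-iodo-3-methyl-1-[5-oxo-4-{[(triisopropylsilyl)oxy]methyl}-2,5-dihydrofuran-3-yl]but-3-en-1-yl methacrylate (ring B butenolide) | C=C(C)C(=O)O[C@H](C/C(C)=C\I)C1=C(CO[Si](C(C)C)(C(C)C)C(C)C)C(=O)OC1 | intermediate
15 | (R)-2-methylglycidol, [(2R)-2-methyloxiran-2-yl]methanol | OC[C@]1(C)CO1 | starting material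
16 | 1,3-dithiane | C1CSCSC1 | starting material
17 | (2S)-3-(1,3-dithian-2-yl)-2-methylpropane-1,2-diol | OC[C@@](C)(O)CC1SCCCS1 | intermediate
18 | (2S)-3-(1,3-dithian-2-yl)-2-methyl-1,2-bis[(triethylsilyl)oxy]propane | CC[Si](CC)(CC)OC[C@@](C)(O[Si](CC)(CC)CC)CC1SCCCS1 | intermediate
19 | (2S)-3-(1,3-dithian-2-yl)-2-methyl-2-[(triethylsilyl)oxy]propanal | O=C[C@@](C)(O[Si](CC)(CC)CC)CC1SCCCS1 | intermediate
20 | 2-(tert-butyldimethylsilyloxy)furan derived from 14 | C=C(C)C(=O)O[C@H](C/C(C)=C\I)c1coc(O[Si](C)(C)C(C)(C)C)c1CO[Si](C(C)C)(C(C)C)C(C)C | intermediate (not isolated)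
21 | vinylogous aldol adduct: 14 carrying at C8 the (2S)-3-(1,3-dithian-2-yl)-1-hydroxy-2-methyl-2-[(triethylsilyl)oxy]propyl chain (C8/C9 diastereomers) | C=C(C)C(=O)O[C@H](C/C(C)=C\I)C1=C(CO[Si](C(C)C)(C(C)C)C(C)C)C(=O)OC1C(O)[C@@](C)(O[Si](CC)(CC)CC)CC2SCCCS2 | intermediate
22 | C9 acetate of 21 | C=C(C)C(=O)O[C@H](C/C(C)=C\I)C1=C(CO[Si](C(C)C)(C(C)C)C(C)C)C(=O)OC1C(OC(C)=O)[C@@](C)(O[Si](CC)(CC)CC)CC2SCCCS2 | intermediate
23 | seco-aldehyde (C2 aldehyde, C3 vinyl iodide, C9 acetate, C10 OTES) | C=C(C)C(=O)O[C@H](C/C(C)=C\I)C1=C(CO[Si](C(C)C)(C(C)C)C(C)C)C(=O)OC1C(OC(C)=O)[C@@](C)(O[Si](CC)(CC)CC)CC=O | intermediate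
24 | (2R,6R,10S,3Z)-macrocyclic allylic alcohol: 9-acetoxy-2-hydroxy-6-(methacryloyloxy)-10-(triethylsilyloxy)-13-(triisopropylsilyloxy)germacra-3,7(11)-dien-12,8-olide | C=C(C)C(=O)O[C@@H]1C/C(C)=C\[C@H](O)C[C@](C)(O[Si](CC)(CC)CC)C(OC(C)=O)C2OC(=O)C(CO[Si](C(C)C)(C(C)C)C(C)C)=C21 | intermediate
25 | C2,C9-diacetate of 24 | C=C(C)C(=O)O[C@@H]1C/C(C)=C\[C@H](OC(C)=O)C[C@](C)(O[Si](CC)(CC)CC)C(OC(C)=O)C2OC(=O)C(CO[Si](C(C)C)(C(C)C)C(C)C)=C21 | intermediate (not isolated)
26 | 10-O-triethylsilyl 13-O-triisopropylsilyl ether of the target | C=C(C)C(=O)O[C@@H]1C/C(C)=C\[C@H](OC(C)=O)C[C@](C)(O[Si](CC)(CC)CC)/C=C2/OC(=O)C(CO[Si](C(C)C)(C(C)C)C(C)C)=C21 | intermediate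
27 | (2R,6R,10S,3Z,8E)-2-acetoxy-10,13-dihydroxy-6-(methacryloyloxy)germacra-3,7(11),8-trien-12,8-olide (CNP0122447.1) | C=C(C)C(=O)O[C@@H]1C/C(C)=C\[C@H](OC(C)=O)C[C@](C)(O)/C=C2/OC(=O)C(CO)=C21 | target

Total step count: 18.
Longest linear sequence: 13 steps (steps 1, 2, 4, 5, 7, 8, 9, 13, 14, 15, 16, 17, 18, from propargyl alcohol).

Steps most likely to fail

Step 16. Closure of the strained ten-membered ring is slow, and the vinylchromium intermediate may attack the two faces of the C2 aldehyde without discrimination, so that the (2S) alcohol accompanies or outweighs the (2R) alcohol. The fallback replaces substrate control by reagent control and sets out from 24 (as its mixture of C2 epimers). Dess–Martin periodinane (NaHCO3, CH2Cl2, 0 °C) oxidizes the allylic alcohol to the macrocyclic (Z)-enone F1. Corey–Bakshi–Shibata reduction with (S)-2-methyl-CBS-oxazaborolidine and catecholborane (toluene, −78 °C), in which the alkenyl group acts as the large substituent, should then deliver the (2R) alcohol only. The fallback comes back to the route at 24.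

Step 13. Bimolecular addition of the silyloxyfuran to the neopentyl-type aldehyde may be slow, so that protodesilylation of the dienol ether and Lewis-acid ionization of the furylic C6 ester take over. The fallback exchanges the order of the two fragment unions: the chromium-mediated coupling, which is indifferent to both problems, joins the fragments at C2–C3, and the vinylogous aldol reaction closes ring A at C8–C9. It sets out from 18 and 14. MeI and CaCO3 in aqueous MeCN unmask 18 to (3S)-3-methyl-3,4-bis[(triethylsilyl)oxy]butanal F2. Intermolecular Nozaki–Hiyama–Kishi coupling of F2 with 14 (CrCl2, NiCl2 cat., DMSO, rt) gives the open-chain C2 allylic alcohol F3, whose C2 epimers are separated. Acetylation (Ac2O, pyridine, DMAP) gives the open-chain C2 acetate F4. Swern oxidation of the primary triethylsilyl ether gives the open-chain C9 aldehyde F5. TBSOTf and Et3N convert it into the silyloxyfuran aldehyde F6, which is added slowly to BF3·OEt2 in CH2Cl2 at −78 °C (high dilution) and should undergo the intramolecular vinylogous Mukaiyama aldol reaction to the macrocyclic C9 alcohol F7. Acetylation of F7 gives the diacetate 25, where the fallback comes back to the route.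

Step 9. The β-silyloxy phosphonate carbanion may expel silanolate faster than it adds to the ketone, and the base may enolize the ketone toward C6 and erode that stereocenter. The fallback closes ring B without a phosphonate carbanion, by an intramolecular Morita–Baylis–Hillman reaction followed by allylic transposition, and sets out from 9. Acryloyl chloride and 2,4,6-collidine (CH2Cl2, −78 °C) acylate the primary hydroxyl to give the primary acrylate F8. Methacrylic anhydride, pyridine and DMAP give the acrylate methacrylate F9. DABCO (MeCN, rt) adds to the acrylate, the resulting enolate attacks the C7 ketone (forming the C7–C11 bond) and loss of the amine gives the α-methylene-β-hydroxy lactone F10. Ph3SiOReO3 (cat., Et2O, 0 °C) transposes the tertiary allylic alcohol to the conjugated hydroxymethyl butenolide F11. TIPSCl and imidazole (DMF) then give 14, where the fallback comes back to the route.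

Further compounds
F1 | step 16 | macrocyclic (Z)-enone, the C2 ketone corresponding to 24 | C=C(C)C(=O)O[C@@H]1C/C(C)=C\C(=O)C[C@](C)(O[Si](CC)(CC)CC)C(OC(C)=O)C2OC(=O)C(CO[Si](C(C)C)(C(C)C)C(C)C)=C21
F2 | step 13 | (3S)-3-methyl-3,4-bis[(triethylsilyl)oxy]butanal | CC[Si](CC)(CC)OC[C@@](C)(O[Si](CC)(CC)CC)CC=O
F3 | step 13 | open-chain C2 allylic alcohol (C2–C3 joined; C9 and C10 as triethylsilyl ethers) | C=C(C)C(=O)O[C@H](C/C(C)=C\[C@H](O)C[C@](C)(O[Si](CC)(CC)CC)CO[Si](CC)(CC)CC)C1=C(CO[Si](C(C)C)(C(C)C)C(C)C)C(=O)OC1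
F4 | step 13 | open-chain C2 acetate | C=C(C)C(=O)O[C@H](C/C(C)=C\[C@H](OC(C)=O)C[C@](C)(O[Si](CC)(CC)CC)CO[Si](CC)(CC)CC)C1=C(CO[Si](C(C)C)(C(C)C)C(C)C)C(=O)OC1
F5 | step 13 | open-chain C9 aldehyde | C=C(C)C(=O)O[C@H](C/C(C)=C\[C@H](OC(C)=O)C[C@](C)(O[Si](CC)(CC)CC)C=O)C1=C(CO[Si](C(C)C)(C(C)C)C(C)C)C(=O)OC1
F6 | step 13 | silyloxyfuran aldehyde | C=C(C)C(=O)O[C@H](C/C(C)=C\[C@H](OC(C)=O)C[C@](C)(O[Si](CC)(CC)CC)C=O)c1coc(O[Si](C)(C)C(C)(C)C)c1CO[Si](C(C)C)(C(C)C)C(C)C
F7 | step 13 | macrocyclic C9 alcohol (C2 acetate) | C=C(C)C(=O)O[C@@H]1C/C(C)=C\[C@H](OC(C)=O)C[C@](C)(O[Si](CC)(CC)CC)C(O)C2OC(=O)C(CO[Si](C(C)C)(C(C)C)C(C)C)=C21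
F8 | step 9 | (3R,5Z)-3-hydroxy-6-iodo-5-methyl-2-oxohex-5-en-1-yl acrylate | C=CC(=O)OCC(=O)[C@H](O)C/C(C)=C\I
F9 | step 9 | (3R,5Z)-6-iodo-3-(methacryloyloxy)-5-methyl-2-oxohex-5-en-1-yl acrylate | C=CC(=O)OCC(=O)[C@H](OC(=O)C(C)=C)C/C(C)=C\I
F10 | step 9 | (1R,3Z)-1-(3-hydroxy-4-methylidene-5-oxooxolan-3-yl)-4-iodo-3-methylbut-3-en-1-yl methacrylate (C7 epimers) | C=C1C(=O)OCC1(O)[C@H](OC(=O)C(C)=C)C/C(C)=C\I
F11 | step 9 | (1R,3Z)-1-[4-(hydroxymethyl)-5-oxo-2,5-dihydrofuran-3-yl]-4-iodo-3-methylbut-3-en-1-yl methacrylate | C=C(C)C(=O)O[C@H](C/C(C)=C\I)C1=C(CO)C(=O)OC1
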